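# Proposed synthesis of eudesm-4(15)-en-6α-yl (E)-p-coumarate (CNP0321375.1)

Eudesmane numbering is used throughout. Ring A is C1–C5 and C10, ring B is C5–C10, C14 is the angular methyl on C10, C15 is the carbon on C4, and C11–C13 form the three-carbon group on C7. α and β refer to the usual drawing with the C10 methyl β. The target is (5S,6S,7S,10R): 5α-H, 6α-O, 7β-isopropyl, 10β-methyl, trans-fused.

## The problem

- **Skeleton.** The target is a trans-fused decalin. C10 carries a quaternary methyl, C4 an exocyclic methylene, and ring B three contiguous stereocentres: C5 (ring-fusion H), C6 (equatorial ester oxygen) and C7 (equatorial isopropyl).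
- **Which centre controls which.** C10 cannot be corrected by equilibration, so it has to be set first and absolutely. The other three are within its reach: C7 lies 1,4 to it across ring B, C5 is its neighbour and is α to C6, and the equatorial C6 oxygen is the thermodynamic arrangement.
- **C6.** A hydride reagent would approach a C6 ketone from the α face, away from the axial C10 methyl, and give the axial alcohol. C6 therefore needs thermodynamic rather than steric control.
- **The 4(15)-alkene.** It is β,γ to C6. At the ketone oxidation level it can slip into conjugation as C4=C5 under acid or base, erasing C5.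
- **The ester.** The p-coumarate has a free phenol, a base-labile ester link and an E-cinnamate that is reducible, photo-isomerisable and a Michael acceptor. It must be attached after every reduction and after any photochemistry.
- **The enabling feature.** Cutting C6–C7 in ring B leaves an aldehyde carbon (C6) on C5 and a C7=C11 isopropylidene at the end of the C10–C9–C8 chain. The six-atom array C6–C5–C10–C9–C8–C7 is the citronellal pattern. A C4=C5 double bond in ring A fixes the geometry of that closure and keeps C15 as a methyl that can later become the methylene.

## Retrosynthesis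

**Ester bond (C6–O acyl).** Target 23 is cut to alcohol 17 and the silyl-protected acid 20, joined as 22 and desilylated last. This keeps the cinnamate out of the reductive and photochemical steps. Acid 20 comes from p-coumaric acid 18 through the bis-silyl derivative 19. The forward reaction must acylate a hindered equatorial alcohol without touching the neighbouring alkene.

**C6–H (carbinol to ketone).** Alcohol 17 is taken back to ketone 16. Reduction under thermodynamic control should give the equatorial 6α-alcohol, which a hydride reagent would not. The ketone is needed in any case for the next retrosynthetic step.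

**C5–H and the alkene position.** β,γ-Enone 16 is traced to conjugated enone 14 through dienol 15. In 14 the C15 methyl is held syn to the C6 carbonyl by ring A, so a light-induced 1,5-hydrogen shift can take a hydrogen only from C15, not from C3. A base-mediated deconjugation would favour the endocyclic 3-ene. The forward step must protonate C5 on the α face and must not let 16 revert.

**Oxidation level at C6 and C11.** Enone 14 comes from allylic alcohol 13 by oxidation, and 13 from dienol 12 by saturating only the isopropenyl group. Both are functional-group changes. They remove the C6 centre created in the ring closure, so only C7 has to be right in 12.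

**C6–C7 (ring B).** Dienol 12 is opened to monocyclic aldehyde 11. Of the ring-B bonds this is the only one whose cleavage gives a carbonyl and an alkene in ene relationship and removes two stereocentres at once. The precursor has one ring and one stereocentre. The forward reaction must form C6–C7 with the C7 substituent cis to the C10 methyl.

**C4–C15 and the C4=C5 double bond.** Enal 11 is derived from keto acetal 9 by methyl addition to the C4 ketone (carbinol 10), acetal hydrolysis and dehydration. This is a 1,3-carbonyl transposition; it places the methyl on C4 and the aldehyde on C5 without any regiochemical choice.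

**C5–C6.** Keto acetal 9 comes from silyl enol ether 8 and a one-carbon electrophile at the formate oxidation level. The enol ether double bond must point toward the quaternary carbon, which deprotonation of the parent ketone would not deliver.

**C10–C14.** Silyl enol ether 8 is the trapped enolate 7 from catalytic asymmetric conjugate addition of the methyl donor 6 to enone 5. This sets the only stereocentre that is not under substrate control and fixes the enolate regiochemistry in the same operation.

**C10–C9.** Enone 5 is assembled from bromide 1 (as Grignard reagent 3) and vinylogous ester 2 through adduct 4. Both are commercial, and the step needs no selectivity.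

## Roads not taken

**Alternative 1: transannular closure of a ten-membered dienol.**
- Cut: C5–C10, back to the (E,E)-germacra-1(10),4-dien-6-ol A1.
- Forward step: acid protonates C1, the C10 cation is captured across the ring by C5, and the C4 cation loses a C15 proton to give alcohol A2, which is identical with 17.
- Merits: one step makes both rings, C5, C10 and the exocyclic methylene, and arrives at the alcohol oxidation level, so the ketone detour is avoided. In endgame length it is clearly better than the chosen plan.
- Weak points: A1 is a ten-membered ring with two E-trisubstituted alkenes and two stereocentres. It is prone to Cope rearrangement and exists as several conformers. Its C6 hydroxyl is allylic to C4=C5 and may ionise under the same acid. The C4 cation can lose a proton toward C3 or C5 or take up water.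
- Comparison: the chosen plan reaches its cyclisation precursor 11 in four steps from commercial materials, and the alkene position in 16 is fixed by geometry rather than by partitioning of a cation.

**Alternative 2: acylation of a desymmetrised cyclohexene.**
- Cut: C4–C5, back to acid chloride A3.
- Forward step: SnCl4 promotes acylation at C5 and loss of HCl gives enone A4.
- Merits: C7 is set early by desymmetrisation. The C4 ketone would later give the methylene by Wittig olefination, which is more robust than the photochemical step of the chosen plan.
- Weak points: A4 has no oxygen at C6 and no C10 methyl. The methyl would have to be added to a tetrasubstituted enone with stereocontrol from C7, which is 1,4-remote. C6 would need a late allylic oxidation in competition with C1 and C9, and C5 would still have to be set.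
- Comparison: the chosen plan carries the C6 oxygen from the ring closure onward and relays C10 to C7 within a ring. It accepts the less robust alkene placement in return.

**Alternative 3: radical conjugate cyclisation.**
- Cut: C9–C10, back to iodo enone A5.
- Forward step: the C9 radical, generated with (Me3Si)3SiH and azobisisobutyronitrile, adds to C10 and the C5 radical is reduced, giving hydroxy ketone A6.
- Merits: the C6 oxygen and C7 are set before cyclisation and never change oxidation level. The C4 ketone again allows a direct Wittig methylenation. In redox economy and in the olefination this road is better.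
- Weak points: the radical must attack a fully substituted enone carbon in a 6-endo mode, in competition with direct reduction. The C10 configuration would depend on the conformation of an acyclic carbinol chain, and A6 is a β-hydroxy ketone, prone to retro-aldol cleavage and elimination under basic olefination. A5 needs an enantio- and diastereoselective aldol-type union at the α-carbon of a β-substituted enone.
- Comparison: the chosen plan sets the quaternary centre by a catalytic conjugate addition with close precedent and controls C7 by a ring constraint.

Key step: step 5

## Route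

Remark on the chemistry: the antipode of the phosphoramidite ligand in step 2 is assumed to be the one that adds methyl to the face of 5 giving the (R)-configured quaternary centre; this would be confirmed on 8 before proceeding. Compounds 9 and 10 are carried as diastereomer mixtures at centres that step 4 removes.

Step 1
Reactants: 1 5-bromo-2-methylpent-2-ene; 2 3-ethoxycyclohex-2-en-1-one
Product: 5 3-(4-methylpent-3-en-1-yl)cyclohex-2-en-1-one, via homoprenylmagnesium bromide 3 (not isolated), via 1,2-adduct carbinol 4 (not isolated)
Conditions: Mg, THF, rt → 40 °C; then 2, THF, 0 °C → rt; then 1 M aq HCl, rt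
Reagents that add atoms: water, O
Why: Stork–Danheiser sequence: the Grignard reagent adds 1,2 to the vinylogous ester, and aqueous acid hydrolyses the enol ether and dehydrates the tertiary carbinol to the transposed 3-alkyl enone. No stereocentre is formed.

Step 2
Reactants: 5 3-(4-methylpent-3-en-1-yl)cyclohex-2-en-1-one; 6 trimethylaluminium
Product: 8 trimethyl{[(3R)-3-methyl-3-(4-methylpent-3-en-1-yl)cyclohex-1-en-1-yl]oxy}silane, via dimethylaluminium enolate 7 (not isolated)
Conditions: Me3Al (1.4 equiv), copper thiophene-2-carboxylate Cu(O2CC4H3S) (2 mol %), chiral biaryl phosphoramidite L* (4 mol %), Et2O, −30 °C; then Me3SiOTf, −30 → 0 °C; Et3N, cold aq NaHCO3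
Reagents that add atoms: trimethylsilyl trifluoromethanesulfonate, C[Si](C)(C)OS(=O)(=O)C(F)(F)F
Why: Copper-catalysed asymmetric conjugate addition of a trialkylaluminium to a 3-alkylcyclohexenone builds the quaternary centre, with the ligand choosing the enone face. Silylating the aluminium enolate in the same flask fixes the enol double bond toward the quaternary carbon, which ketone deprotonation would not give.

Step 3
Reactants: 8 trimethyl{[(3R)-3-methyl-3-(4-methylpent-3-en-1-yl)cyclohex-1-en-1-yl]oxy}silane
Product: 9 (3R)-2-(dimethoxymethyl)-3-methyl-3-(4-methylpent-3-en-1-yl)cyclohexan-1-one (both C2 epimers)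
Conditions: HC(OMe)3 (1.5 equiv), Me3SiOTf (5 mol %), CH2Cl2, −78 °C; Et3N
Reagents that add atoms: trimethyl orthoformate, COC(OC)OC
Why: Mukaiyama-type alkylation: the dimethoxycarbenium ion from the orthoformate is small enough for the neopentyl enol carbon and is taken up by the silyl enol ether far faster than by the side-chain alkene. The new C2 centre is unselective and is removed in step 4.

Step 4
Reactants: 9 (3R)-2-(dimethoxymethyl)-3-methyl-3-(4-methylpent-3-en-1-yl)cyclohexan-1-one
Product: 11 (6R)-2,6-dimethyl-6-(4-methylpent-3-en-1-yl)cyclohex-1-ene-1-carbaldehyde, via tertiary carbinol acetal 10 (not isolated)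
Conditions: MeLi, CeCl3, THF, −78 °C; then 2 M aq HCl, THF, 0 °C → rt
Reagents that add atoms: methyllithium, [Li]C; water, O
Why: The organocerium reagent adds to the hindered ketone without enolising it. Aqueous acid frees the aldehyde, and the β-hydroxy aldehyde dehydrates into conjugation (1,3-carbonyl transposition to a 2-methylcycloalk-1-enecarbaldehyde); dilute acid at room temperature should spare the trisubstituted side-chain alkene.

Step 5
Reactants: 11 (6R)-2,6-dimethyl-6-(4-methylpent-3-en-1-yl)cyclohex-1-ene-1-carbaldehyde
Product: 12 (6S,7S,10R)-eudesma-4,11-dien-6-ol (6α-hydroxy, 7β-isopropenyl, 10β-methyl)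
Conditions: Me2AlCl (1.5 equiv), CH2Cl2, −78 → 0 °C; aq potassium sodium tartrate
Reagents that add atoms: none
Why: Me2AlCl binds the aldehyde oxygen of 11, and the C7=C11 alkene adds through C7 to C6 while a hydrogen of a C11 methyl passes to oxygen in a six-centre array, so the C6–C7 bond, the O–H bond and the isopropenyl double bond form together (Lewis-acid carbonyl-ene reaction; closest known case: citronellal to isopulegol). Ring B closes as a six-membered ring with both reacting π bonds outside it (exo at the carbonyl and exo at the alkene), in a chair fused to the hydrogen-transfer array. Because ring A holds C1 near the plane of C4=C5, only the chair with the C10 methyl axial on the forming ring is open; the isopropylidene unit takes the equatorial site at C7, so the isopropenyl group ends cis to the C10 methyl (7β) and C7 is controlled by C10. The complexed oxygen is expected equatorial too, giving the 6α-alcohol trans to isopropenyl; allylic strain against the C4 methyl may divert part of the material to the 6β-epimer, which is harmless because C6 becomes a ketone in step 7. The step needs 1,2- rather than 1,4-attack on the enal and a concerted rather than cationic course: the fully substituted C4 disfavours conjugate attack, and Me2AlCl consumes stray protons with loss of methane, which suppresses proton-catalysed Prins pathways.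

Step 6
Reactants: 12 (6S,7S,10R)-eudesma-4,11-dien-6-ol
Product: 13 (6S,7S,10R)-eudesm-4-en-6-ol
Conditions: H2 (1 atm), RhCl(PPh3)3 (5 mol %), benzene/EtOH, rt
Reagents that add atoms: none
Why: Homogeneous hydrogenation with RhCl(PPh3)3 reduces the 1,1-disubstituted isopropenyl group and leaves the tetrasubstituted C4=C5 bond. No new stereocentre arises.

Step 7
Reactants: 13 (6S,7S,10R)-eudesm-4-en-6-ol
Product: 14 (7S,10R)-eudesm-4-en-6-one
Conditions: Dess–Martin periodinane, CH2Cl2, 0 °C → rt
Reagents that add atoms: none
Why: Dess–Martin oxidation of the allylic alcohol gives the s-cis enone from either C6 epimer. C7 is now α to the carbonyl, but its equatorial isopropyl group is the stable arrangement.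

Step 8
Reactants: 14 (7S,10R)-eudesm-4-en-6-one
Product: 16 (5S,7S,10R)-eudesm-4(15)-en-6-one (5α-H), via dienol 15 (not isolated)
Conditions: hν (350 nm, Pyrex), 1,2-dimethylimidazole (0.2 equiv), degassed MeOH, rt; stopped before full conversion, 14 recycled
Reagents that add atoms: none
Why: Photoenolisation (photochemical deconjugation of an s-cis β-alkyl enone): the excited carbonyl takes a hydrogen from C15, the only γ-carbon held syn to it, through a six-membered array to give dienol 15. Weak-base-catalysed ketonisation protonates C5 on the α face, anti to the axial C10 methyl, which gives the trans ring fusion.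

Step 9
Reactants: 16 (5S,7S,10R)-eudesm-4(15)-en-6-one
Product: 17 (5S,6S,7S,10R)-eudesm-4(15)-en-6-ol (6α-hydroxy)
Conditions: Li, NH3(l)/THF, EtOH, −78 °C; NH4Cl
Reagents that add atoms: none
Why: Dissolving-metal reduction through the ketyl gives the thermodynamically preferred equatorial alcohol, where hydride reagents would give the axial one by attack anti to the C10 methyl. The isolated 1,1-disubstituted alkene is not reduced, and the proton source limits enolisation.

Step 10
Reactants: 18 (E)-3-(4-hydroxyphenyl)prop-2-enoic acid (p-coumaric acid)
Product: 20 (E)-3-[4-(tert-butyldimethylsilyloxy)phenyl]prop-2-enoic acid, via bis-silyl derivative 19 (not isolated)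
Conditions: TBSCl (2.2 equiv), imidazole, DMF, rt; then AcOH/THF/H2O, rt
Reagents that add atoms: tert-butyldimethylsilyl chloride, CC(C)(C)[Si](C)(C)Cl
Why: Both acidic groups are silylated, and the labile silyl ester is then hydrolysed selectively while the aryl silyl ether stays.

Step 11
Reactants: 17 (5S,6S,7S,10R)-eudesm-4(15)-en-6-ol; 20 (E)-3-[4-(tert-butyldimethylsilyloxy)phenyl]prop-2-enoic acid
Product: 22 (5S,6S,7S,10R)-eudesm-4(15)-en-6-yl (E)-3-[4-(tert-butyldimethylsilyloxy)phenyl]prop-2-enoate, via mixed anhydride 21 (not isolated)
Conditions: 2,4,6-Cl3C6H2COCl, Et3N, THF, rt; then 17, DMAP, toluene, rt → 60 °C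
Reagents that add atoms: none
Why: Yamaguchi esterification: DMAP transfers the cinnamoyl group from the mixed anhydride to the hindered equatorial alcohol. The C–O bond at C6 is untouched, so configuration and E geometry are kept.

Step 12
Reactants: 22 (5S,6S,7S,10R)-eudesm-4(15)-en-6-yl (E)-3-[4-(tert-butyldimethylsilyloxy)phenyl]prop-2-enoate
Product: 23 (5S,6S,7S,10R)-eudesm-4(15)-en-6-yl (E)-3-(4-hydroxyphenyl)prop-2-enoate
Conditions: Bu4NF, AcOH, THF, 0 °C
Reagents that add atoms: none
Why: Fluoride cleaves the aryl silyl ether. The acetic acid buffer keeps the phenoxide from attacking the ester.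

## Compound list

1 | 5-bromo-2-methylpent-2-ene | CC(C)=CCCBr | starting material
2 | 3-ethoxycyclohex-2-en-1-one | CCOC1=CC(=O)CCC1 | starting material
3 | (4-methylpent-3-en-1-yl)magnesium bromide | CC(C)=CCC[Mg]Br | intermediate
4 | 3-ethoxy-1-(4-methylpent-3-en-1-yl)cyclohex-2-en-1-ol (racemic) | CCOC1=CC(O)(CCC=C(C)C)CCC1 | intermediate
5 | 3-(4-methylpent-3-en-1-yl)cyclohex-2-en-1-one | O=C1C=C(CCC=C(C)C)CCC1 | intermediate
6 | trimethylaluminium | C[Al](C)C | starting material
7 | dimethylaluminium (3R)-3-methyl-3-(4-methylpent-3-en-1-yl)cyclohex-1-en-1-olate | C[Al](C)OC1=C[C@@](C)(CCC=C(C)C)CCC1 | intermediate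
8 | trimethyl{[(3R)-3-methyl-3-(4-methylpent-3-en-1-yl)cyclohex-1-en-1-yl]oxy}silane | C[Si](C)(C)OC1=C[C@@](C)(CCC=C(C)C)CCC1 | intermediate
9 | (3R)-2-(dimethoxymethyl)-3-methyl-3-(4-methylpent-3-en-1-yl)cyclohexan-1-one, both C2 epimers | COC(OC)C1C(=O)CCC[C@]1(C)CCC=C(C)C | intermediate
10 | (3R)-2-(dimethoxymethyl)-1,3-dimethyl-3-(4-methylpent-3-en-1-yl)cyclohexan-1-ol, mixture at C1 and C2 | COC(OC)C1C(C)(O)CCC[C@]1(C)CCC=C(C)C | intermediate
11 | (6R)-2,6-dimethyl-6-(4-methylpent-3-en-1-yl)cyclohex-1-ene-1-carbaldehyde | CC1=C(C=O)[C@@](C)(CCC=C(C)C)CCC1 | intermediate
12 | (6S,7S,10R)-eudesma-4,11-dien-6-ol (6α-OH, 7β-isopropenyl, 10β-methyl) | CC=1CCC[C@]2(C)CC[C@@H](C(C)=C)[C@H](O)C=12 | intermediate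
13 | (6S,7S,10R)-eudesm-4-en-6-ol | CC=1CCC[C@]2(C)CC[C@@H](C(C)C)[C@H](O)C=12 | intermediate
14 | (7S,10R)-eudesm-4-en-6-one | CC=1CCC[C@]2(C)CC[C@@H](C(C)C)C(=O)C=12 | intermediate
15 | (7S,10R)-eudesma-4(15),5-dien-6-ol | C=C1CCC[C@]2(C)CC[C@@H](C(C)C)C(O)=C12 | intermediate
16 | (5S,7S,10R)-eudesm-4(15)-en-6-one (5α-H, trans-fused) | C=C1CCC[C@]2(C)CC[C@@H](C(C)C)C(=O)[C@@H]12 | intermediate
17 | (5S,6S,7S,10R)-eudesm-4(15)-en-6-ol (6α-OH) | C=C1CCC[C@]2(C)CC[C@@H](C(C)C)[C@H](O)[C@@H]12 | intermediate
18 | (E)-3-(4-hydroxyphenyl)prop-2-enoic acid | OC(=O)/C=C/c1ccc(O)cc1 | starting material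
19 | tert-butyldimethylsilyl (E)-3-[4-(tert-butyldimethylsilyloxy)phenyl]prop-2-enoate | CC(C)(C)[Si](C)(C)OC(=O)/C=C/c1ccc(O[Si](C)(C)C(C)(C)C)cc1 | intermediate
20 | (E)-3-[4-(tert-butyldimethylsilyloxy)phenyl]prop-2-enoic acid | CC(C)(C)[Si](C)(C)Oc1ccc(/C=C/C(=O)O)cc1 | intermediate
21 | (E)-3-[4-(tert-butyldimethylsilyloxy)phenyl]prop-2-enoic 2,4,6-trichlorobenzoic anhydride | CC(C)(C)[Si](C)(C)Oc1ccc(/C=C/C(=O)OC(=O)c2c(Cl)cc(Cl)cc2Cl)cc1 | intermediate
22 | (5S,6S,7S,10R)-eudesm-4(15)-en-6-yl (E)-3-[4-(tert-butyldimethylsilyloxy)phenyl]prop-2-enoate | C=C1CCC[C@]2(C)CC[C@@H](C(C)C)[C@H](OC(=O)/C=C/c3ccc(O[Si](C)(C)C(C)(C)C)cc3)[C@@H]12 | intermediate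
23 | (5S,6S,7S,10R)-eudesm-4(15)-en-6-yl (E)-3-(4-hydroxyphenyl)prop-2-enoate | C=C1CCC[C@]2(C)CC[C@@H](C(C)C)[C@H](OC(=O)/C=C/c3ccc(O)cc3)[C@@H]12 | target

## Step count and least certain steps

Total: 12 steps. Longest linear sequence: 11 steps (steps 1–9, 11 and 12); step 10 prepares the acid partner.

**Step 5 (key step).**
- What may go wrong: the alkene may attack the Lewis-acid-activated enal at C4 instead of C6. The closure may run stepwise through the C11 cation, with chloride capture or unselective proton loss. Selectivity at C7 may erode through a chair with the alkene axial. The conjugated, fully substituted aldehyde may also react too slowly.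
- Fallback: run the closure from 11 as a deliberate Prins cyclisation with SnCl4 in CH2Cl2 at −78 °C, so that the C11 cation is captured by chloride, giving 11-chloroeudesm-4-en-6α-ol F1. Radical dechlorination of this tertiary chloride with Bu3SnH and azobisisobutyronitrile in toluene at 80 °C returns to the route at 13 and makes step 6 unnecessary. The same C6–C7 bond and the same chair are used.

**Step 8.**
- What may go wrong: the β,γ-enone may reconjugate on prolonged contact with base or silica. Over-irradiation may cause secondary photochemistry of 16 (acyl shift, or hydrogen abstraction from the isopropyl methyls). C5 may be protonated on the wrong face.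
- Fallback: ground-state deconjugation from 14. LiN(i-Pr)2 with hexamethylphosphoramide in THF at −78 °C, coordinated to the carbonyl, removes the syn C15 hydrogen to give the lithium dienolate of eudesma-4(15),5-dien-6-ol F2. Inverse quench into cold acetic acid/THF protonates kinetically at C5, anti to the C10 methyl, and returns to the route at 16. Competing deprotonation at C7 only regenerates 14.

**Step 9.**
- What may go wrong: enolisation by alkoxide or amide before electron transfer would reconjugate the enone, which is then over-reduced. Equatorial selectivity at C6 may be incomplete.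
- Fallback: from 16, reduce with LiBH(s-Bu)3 in THF at −78 °C, which attacks the α face and gives the axial alcohol (5S,6R,7S,10R)-eudesm-4(15)-en-6-ol F3. A Mitsunobu reaction of F3 with acid 20 (PPh3, diisopropyl azodicarboxylate, toluene) inverts C6 while forming the ester and returns to the route at 22, replacing steps 9 and 11.

**Step 2.**
- What may go wrong: facial discrimination may be insufficient with the long 3-substituent. O-silylation of the aluminium enolate may be incomplete, giving the ketone, from which the regiodefined enol derivative cannot be recovered.
- Fallback: interchange the two alkyl groups. Starting from 1, converted into Grignard reagent 3 as in step 1, add 3 to 3-methylcyclohex-2-en-1-one F4 under Cu(OTf)2 with a chiral N-heterocyclic carbene ligand. Silylating the resulting bromomagnesium (3R)-3-methyl-3-(4-methylpent-3-en-1-yl)cyclohex-1-en-1-olate F5 with Me3SiCl/Et3N returns to the route at 8. Step 1 is then not needed.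

## Further compounds

F1 | step 5 | 11-chloroeudesm-4-en-6α-ol (7β side chain, 10β-methyl) | CC=1CCC[C@]2(C)CC[C@@H](C(C)(C)Cl)[C@H](O)C=12
F2 | step 8 | lithium (7S,10R)-eudesma-4(15),5-dien-6-olate | C=C1CCC[C@]2(C)CC[C@@H](C(C)C)C(O[Li])=C12
F3 | step 9 | (5S,6R,7S,10R)-eudesm-4(15)-en-6-ol (6β-OH) | C=C1CCC[C@]2(C)CC[C@@H](C(C)C)[C@@H](O)[C@@H]12
F4 | step 2 | 3-methylcyclohex-2-en-1-one | CC1=CC(=O)CCC1
F5 | step 2 | bromomagnesium (3R)-3-methyl-3-(4-methylpent-3-en-1-yl)cyclohex-1-en-1-olate | Br[Mg]OC1=C[C@@](C)(CCC=C(C)C)CCC1
A1 | alternative 1 | (1(10)E,4E,6S,7S)-germacra-1(10),4-dien-6-ol | C/C1=C\CC/C(C)=C/[C@@H](O)[C@H](C(C)C)CC1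
A2 | alternative 1 | (5S,6S,7S,10R)-eudesm-4(15)-en-6-ol | C=C1CCC[C@]2(C)CC[C@@H](C(C)C)[C@H](O)[C@@H]12
A3 | alternative 2 | 4-[(4R)-4-(propan-2-yl)cyclohex-1-en-1-yl]butanoyl chloride | O=C(Cl)CCCC1=CC[C@H](C(C)C)CC1
A4 | alternative 2 | (7R)-7-(propan-2-yl)-3,4,5,6,7,8-hexahydronaphthalen-1(2H)-one | O=C1CCCC2=C1C[C@H](C(C)C)CC2
A5 | alternative 3 | 2-[(1S,2S)-1-hydroxy-4-iodo-2-(propan-2-yl)butyl]-3-methylcyclohex-2-en-1-one | CC1=C(C(=O)CCC1)[C@@H](O)[C@H](C(C)C)CCI
A6 | alternative 3 | trans-fused 6α-hydroxy-7β-isopropyl-10β-methyl-15-noreudesman-4-one (5α-H) | O=C1CCC[C@]2(C)CC[C@@H](C(C)C)[C@H](O)[C@@H]12
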